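**Plan**

- Enabling feature: ring A (C1' carboxyl, C2' OH, C3' CHO, C4' OH, C5' CH3, C6' CH3) is a C-methylated orsellinate, that is, the aldol-aromatization product of a 3,5,7-triketo acid closed between C1' and C6'. Ring B is the C5-methyl homologue of commercial atraric acid and carries no aromatic C–H.
- Retrosynthetic cuts, in order: the C3'–CHO bond; the depside C1'(=O)–O bond to ring B; the C1'–C6' bond of ring A (aldol); then C5'–C6' and C3'–C4' of the open chain (two enolate acylations). In ring B the C5–CH3 bond is cut (formylation, then hydrogenolysis).
- Forward: the chain is built on a dioxinone (steps 1, 2), ring A closes as a benzodioxinone (step 3) and its phenol is benzylated (step 4). Ring B is made from atraric acid (steps 5, 6).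
- The rings are joined by phenoxide opening of the acylal (step 7), followed by debenzylation (step 8) and formylation at C3', the only aromatic C–H left (step 9).
- Stereochemistry: the target has no stereocentre. The racemic, enolizable centre of the diketone and the two transient centres of the aldol adduct disappear on aromatization.

Key step: step 3

Remark: the C7 hydroxyl of the benzodioxinone is carried as a benzyl ether, because an aryl silyl ether para to the carbonyl could pass its silyl group to the phenoxide used in the coupling; diketone 8 is racemic, exists as keto–enol tautomers and is meant to be used without purification.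

**Route**

Step 1
Reactants: 1 2,2,6-trimethyl-4H-1,3-dioxin-4-one; 2 propanoyl chloride
Product: 4 2,2-dimethyl-6-(2-oxobutyl)-4H-1,3-dioxin-4-one, via lithium dienolate 3 (not isolated)
Conditions: LiN(SiMe3)2 (1.05 equiv per 1), THF, −78 °C; then 2 (0.5 equiv), −78 °C; 1 M HCl
Reagents that add atoms: none
Why: This is a crossed Claisen condensation at the γ-carbon of a vinylogous ester enolate: the base removes a proton from the C6 methyl group, dienolate 3 attacks the acid chloride through its terminal carbon to form the future C3'–C4' bond, and because 4 is more acidic than 1 a second equivalent of 3 is consumed as base, which is why 2 is the limiting reagent.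

Step 2
Reactants: 4 2,2-dimethyl-6-(2-oxobutyl)-4H-1,3-dioxin-4-one; 5 N-methoxy-N-methylacetamide
Product: 8 2,2-dimethyl-6-(3-methyl-2,4-dioxopentyl)-4H-1,3-dioxin-4-one, via dilithium dianion 6 (not isolated), via tetrahedral adduct 7 (not isolated)
Conditions: LiN(iPr)2 (2.2 equiv), THF, −78 to −40 °C; then 5, −78 to −20 °C; 1 M HCl at −78 °C
Reagents that add atoms: none
Why: This is the Claisen-type acylation of a β-dicarbonyl dianion with a Weinreb amide: the first equivalent of base forms the extended enolate between ketone and dioxinone, the second deprotonates the ethyl CH2, and this most basic carbon attacks 5 to form the C5'–C6' bond, the chelated adduct 7 keeping the acetyl group masked until the cold acid quench so that neither over-addition nor proton transfer from the new 1,3-diketone should interfere.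

Step 3
Reactants: 8 2,2-dimethyl-6-(3-methyl-2,4-dioxopentyl)-4H-1,3-dioxin-4-one
Product: 10 7-hydroxy-2,2,5,6-tetramethyl-4H-1,3-benzodioxin-4-one, via aldol adduct 9 (not isolated)
Conditions: Et3N, CH2Cl2, rt
Reagents that add atoms: none
Why: Triethylamine deprotonates the methylene between the ketone and the dioxinone, and the extended enolate carries its charge to C5 of the heterocycle, the α-carbon of a β-alkoxy enoate, which adds to the terminal methyl ketone and forms the C1'–C6' bond of ring A as aldol adduct 9. β-Elimination of water and enolization of the remaining ring ketone (the future C4' hydroxyl) should then give the arene, so the step is an intramolecular aldol condensation with aromatization, the laboratory counterpart of orsellinate biosynthesis and an established reaction of diketo-dioxinones with amine bases. The carbocycle closes in a 6-(enolendo)-exo-trig mode, with the C5=C6 enol ether double bond inside the new ring and the ketone oxygen outside it. No new stereocentre persists, since the two sp3 centres of 9 and the racemic centre of 8 all become aromatic carbons. The selectivity needed is carbon over oxygen cyclization (aldol against 4-pyranone formation or Claisen-type closure onto the acylal carbonyl); it is secured by the mild, non-nucleophilic amine, by the weak electrophilicity of the acylal carbonyl, and by geometry, because the terminal ketone is the only carbonyl that C5 can reach through a six-membered transition state, while the gain of aromaticity makes the carbon pathway irreversible.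

Step 4
Reactants: 10 7-hydroxy-2,2,5,6-tetramethyl-4H-1,3-benzodioxin-4-one
Product: 11 7-(benzyloxy)-2,2,5,6-tetramethyl-4H-1,3-benzodioxin-4-one
Conditions: BnBr, K2CO3, acetone, reflux
Reagents that add atoms: benzyl bromide, BrCc1ccccc1
Why: This is a Williamson ether synthesis on the only phenol, which must be masked because its anion, conjugated through the ring with the acylal carbonyl, would switch off the electrophile of step 7, and the acylal is inert to K2CO3 in an aprotic solvent.

Step 5
Reactants: 12 methyl 2,4-dihydroxy-3,6-dimethylbenzoate (atraric acid)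
Product: 14 methyl 5-formyl-2,4-dihydroxy-3,6-dimethylbenzoate, via α-chloro ether 13 (not isolated)
Conditions: Cl2CHOMe, TiCl4, CH2Cl2, −10 to 0 °C; then ice, 1 M HCl
Reagents that add atoms: dichloromethyl methyl ether, COC(Cl)Cl; water, O
Why: This is a Rieche formylation (Friedel–Crafts reaction of the TiCl4-activated dichloromethyl ether) at C5, the only unsubstituted ring carbon, which is ortho to the C4 hydroxyl and para to the C2 hydroxyl, and the α-chloro ether 13 is hydrolysed to the aldehyde on aqueous work-up.

Step 6
Reactants: 14 methyl 5-formyl-2,4-dihydroxy-3,6-dimethylbenzoate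
Product: 16 methyl 2,4-dihydroxy-3,5,6-trimethylbenzoate, via benzylic alcohol 15 (not isolated)
Conditions: H2 (3 bar), 10% Pd/C, AcOH, cat. HCl, rt
Reagents that add atoms: none
Why: This is the catalytic hydrogenolysis of an electron-rich aryl aldehyde to a methyl group: hydrogenation gives benzylic alcohol 15, whose C–O bond, activated by the ortho and para hydroxyls and by acid, is cleaved on the same catalyst, while ester and arene should be untouched under these mild conditions.

Step 7
Reactants: 11 7-(benzyloxy)-2,2,5,6-tetramethyl-4H-1,3-benzodioxin-4-one; 16 methyl 2,4-dihydroxy-3,5,6-trimethylbenzoate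
Product: 18 3-hydroxy-4-(methoxycarbonyl)-2,5,6-trimethylphenyl 4-(benzyloxy)-2-hydroxy-5,6-dimethylbenzoate, via sodium phenoxide 17 (not isolated)
Conditions: 16 (1.2 equiv), NaH (1.2 equiv), THF–DMF, 0 °C; then 11, 50 °C; 1 M HCl
Reagents that add atoms: none
Why: This is a nucleophilic acyl substitution at an acylal (transesterification with ring opening): one equivalent of NaH ionizes the more acidic, non-chelated C4 hydroxyl of 16 while the C2 hydroxyl stays hydrogen-bonded to the ester, phenoxide 17 adds to the C4 carbonyl of 11, and collapse of the adduct with irreversible loss of acetone releases the chelated C2' phenoxide and so drives formation of the doubly ortho-substituted aryl ester.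

Step 8
Reactants: 18 3-hydroxy-4-(methoxycarbonyl)-2,5,6-trimethylphenyl 4-(benzyloxy)-2-hydroxy-5,6-dimethylbenzoate
Product: 19 3-hydroxy-4-(methoxycarbonyl)-2,5,6-trimethylphenyl 2,4-dihydroxy-5,6-dimethylbenzoate
Conditions: H2 (1 atm), 10% Pd/C, EtOAc, rt
Reagents that add atoms: none
Why: This is the hydrogenolysis of a benzyl aryl ether, which should leave the aryl ester, the methyl ester and both arenes intact and frees the C4' hydroxyl that, together with the C2' hydroxyl, activates C3'.

Step 9
Reactants: 19 3-hydroxy-4-(methoxycarbonyl)-2,5,6-trimethylphenyl 2,4-dihydroxy-5,6-dimethylbenzoate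
Product: 21 pseudocyphellarin A, via α-chloro ether 20 (not isolated)
Conditions: Cl2CHOMe, TiCl4 (excess), CH2Cl2, −20 to 0 °C; then ice, 1 M HCl
Reagents that add atoms: dichloromethyl methyl ether, COC(Cl)Cl; water, O
Why: This is a Rieche formylation at C3', the only aromatic C–H of the molecule (ring B is hexasubstituted), which lies between two hydroxyls that bind TiCl4 and direct the electrophile, and the α-chloro ether 20 is hydrolysed on work-up to the doubly hydrogen-bonded aldehyde.

**Compound list**

1 | 2,2,6-trimethyl-4H-1,3-dioxin-4-one | CC1=CC(=O)OC(C)(C)O1 | starting material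
2 | propanoyl chloride | CCC(Cl)=O | starting material
3 | lithium 2,2-dimethyl-6-methylidene-6H-1,3-dioxin-4-olate (lithium dienolate of 1, not isolated) | C=C1C=C(O[Li])OC(C)(C)O1 | intermediate
4 | 2,2-dimethyl-6-(2-oxobutyl)-4H-1,3-dioxin-4-one | CCC(=O)CC1=CC(=O)OC(C)(C)O1 | intermediate
5 | N-methoxy-N-methylacetamide | CON(C)C(C)=O | starting material
6 | dilithium dianion of 4 (enolate of the ethyl ketone joined to the dioxinone dienolate, not isolated) | CC=C(O[Li])C=C1C=C(O[Li])OC(C)(C)O1 | intermediate
7 | lithium-chelated tetrahedral adduct of 6 and 5 (not isolated) | CON(C)C(C)(O[Li])C(C)C(=O)C=C1C=C(O[Li])OC(C)(C)O1 | intermediate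
8 | 2,2-dimethyl-6-(3-methyl-2,4-dioxopentyl)-4H-1,3-dioxin-4-one (racemic, keto–enol mixture) | CC(=O)C(C)C(=O)CC1=CC(=O)OC(C)(C)O1 | intermediate
9 | 5-hydroxy-2,2,5,6-tetramethyl-5,6-dihydro-4H-1,3-benzodioxine-4,7(8H)-dione (aldol adduct, mixture of diastereomers, not isolated) | CC1C(=O)CC2=C(C(=O)OC(C)(C)O2)C1(C)O | intermediate
10 | 7-hydroxy-2,2,5,6-tetramethyl-4H-1,3-benzodioxin-4-one | Cc1c(C)c2c(cc1O)OC(C)(C)OC2=O | intermediate
11 | 7-(benzyloxy)-2,2,5,6-tetramethyl-4H-1,3-benzodioxin-4-one | Cc1c(C)c2c(cc1OCc3ccccc3)OC(C)(C)OC2=O | intermediate
12 | methyl 2,4-dihydroxy-3,6-dimethylbenzoate (atraric acid) | COC(=O)c1c(C)cc(O)c(C)c1O | starting material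
13 | methyl 5-[chloro(methoxy)methyl]-2,4-dihydroxy-3,6-dimethylbenzoate (as its titanium complex, not isolated) | COC(=O)c1c(C)c(C(Cl)OC)c(O)c(C)c1O | intermediate
14 | methyl 5-formyl-2,4-dihydroxy-3,6-dimethylbenzoate | COC(=O)c1c(C)c(C=O)c(O)c(C)c1O | intermediate
15 | methyl 2,4-dihydroxy-5-(hydroxymethyl)-3,6-dimethylbenzoate (not isolated) | COC(=O)c1c(C)c(CO)c(O)c(C)c1O | intermediate
16 | methyl 2,4-dihydroxy-3,5,6-trimethylbenzoate | COC(=O)c1c(C)c(C)c(O)c(C)c1O | intermediate
17 | sodium 3-hydroxy-4-(methoxycarbonyl)-2,5,6-trimethylphenoxide (not isolated) | COC(=O)c1c(C)c(C)c([O-])c(C)c1O.[Na+] | intermediate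
18 | 3-hydroxy-4-(methoxycarbonyl)-2,5,6-trimethylphenyl 4-(benzyloxy)-2-hydroxy-5,6-dimethylbenzoate | COC(=O)c1c(C)c(C)c(OC(=O)c2c(C)c(C)c(OCc3ccccc3)cc2O)c(C)c1O | intermediate
19 | 3-hydroxy-4-(methoxycarbonyl)-2,5,6-trimethylphenyl 2,4-dihydroxy-5,6-dimethylbenzoate | COC(=O)c1c(C)c(C)c(OC(=O)c2c(C)c(C)c(O)cc2O)c(C)c1O | intermediate
20 | 3-hydroxy-4-(methoxycarbonyl)-2,5,6-trimethylphenyl 3-[chloro(methoxy)methyl]-2,4-dihydroxy-5,6-dimethylbenzoate (as its titanium complex, not isolated) | COC(=O)c1c(C)c(C)c(OC(=O)c2c(C)c(C)c(O)c(C(Cl)OC)c2O)c(C)c1O | intermediate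
21 | pseudocyphellarin A, 3-hydroxy-4-(methoxycarbonyl)-2,5,6-trimethylphenyl 3-formyl-2,4-dihydroxy-5,6-dimethylbenzoate | COC(=O)c1c(C)c(C)c(OC(=O)c2c(C)c(C)c(O)c(C=O)c2O)c(C)c1O | target

**Step count**

Total: 9 steps. Longest linear sequence: 7 steps (1, 2, 3, 4, 7, 8, 9) from dioxinone 1; ring B is a 2-step branch (5, 6).

**Steps most likely to fail**

Step 7. The phenoxide is flanked by two methyl groups and weakened by its para ester, and the carbonyl it must reach has an ortho methyl of its own. Addition may therefore be slow, and the tetrahedral adduct may return to the starting materials faster than it opens; forcing the reaction could then lead to benzyl or acyl scrambling. The fallback sets out from 11. The acylal would be saponified with KOH in aqueous DMSO and acidified, with loss of acetone, to give 4-(benzyloxy)-2-hydroxy-5,6-dimethylbenzoic acid F1. F1 would then be condensed with phenol 16 by trifluoroacetic anhydride in toluene at room temperature, the mixed-anhydride esterification long used for depsides, which should acylate the free C4 hydroxyl of 16. The route is rejoined at 18.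

Step 9. The aryl ester may be cleaved or may migrate in a Fries-type process under TiCl4, or formylation may stall because the ring is deactivated by the ester and by titanium phenoxide formation. The fallback sets out from 10 and puts the aldehyde in before the rings are joined. Rieche formylation at C8 of the benzodioxinone, its only free position, should give 7-hydroxy-2,2,5,6-tetramethyl-4-oxo-4H-1,3-benzodioxine-8-carbaldehyde F2. KOH in aqueous THF followed by acid would open the acylal, with loss of acetone, to 3-formyl-2,4-dihydroxy-5,6-dimethylbenzoic acid F3. Carbodiimide esterification (DCC, toluene–ether) of F3 with phenol 16, in which the chelated phenols of F3 should stay unreactive, would then give the target directly. The route is rejoined at 21, and steps 4, 7 and 8 are bypassed.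

Step 2. The second deprotonation may be incomplete, or the secondary carbanion may add only sluggishly to the amide, so that proton transfer and self-condensation compete; the diketone may also cyclize during work-up. The fallback sets out from 4. The same dianion would be trapped at −78 °C with acetaldehyde, a far faster electrophile, in an aldol addition that should give 6-(4-hydroxy-3-methyl-2-oxopentyl)-2,2-dimethyl-4H-1,3-dioxin-4-one F4 as a mixture of diastereomers. Dess–Martin periodinane in CH2Cl2 would then oxidize the secondary alcohol to the 1,3-diketone. The route is rejoined at 8.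

**Further compounds**

F1 | step 7 | 4-(benzyloxy)-2-hydroxy-5,6-dimethylbenzoic acid | Cc1c(C)c(C(=O)O)c(O)cc1OCc2ccccc2
F2 | step 9 | 7-hydroxy-2,2,5,6-tetramethyl-4-oxo-4H-1,3-benzodioxine-8-carbaldehyde | Cc1c(C)c2c(c(C=O)c1O)OC(C)(C)OC2=O
F3 | step 9 | 3-formyl-2,4-dihydroxy-5,6-dimethylbenzoic acid | Cc1c(C)c(C(=O)O)c(O)c(C=O)c1O
F4 | step 2 | 6-(4-hydroxy-3-methyl-2-oxopentyl)-2,2-dimethyl-4H-1,3-dioxin-4-one | CC(O)C(C)C(=O)CC1=CC(=O)OC(C)(C)O1
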